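**Retrosynthetic overview**

1. The target comes from double O-acetylation (step 10) of the bis(5-chloro-7-hydroxy) dimer, which comes from double chlorination at C5/C5' (step 9) of the chlorine-free bis(7-hydroxy) vinylogous pyridone dimer.
2. Key disconnection, made on both halves at once: ring B by a pyridine-type [3+3] heteroannulation of the putrescine bis-enaminone (N2–C1=C8a, acylated by C8) with an alkynone (C5H3–C4a≡C4–C3(=O)–dienyl), forming C8a–C4a and N2–C3; ring A then closes by Claisen acylation C5→C6.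
3. Enabling feature: ring B (N2, C1, C8a, C4a, C4, C3) is the anhydrobase of a 1-alkyl-3-acyl-4-methylpyridinium, with exocyclic C5 as the former picolinium methyl and C8 as the 3-acyl carbonyl. Ring B therefore forms by enaminone-plus-ynone pyridine logic, and the acidic methyl C5 sits six atoms from C6.
4. C6–C7–C8 with O7 and the C7 methyl is (R)-lactic acid: its pivalaldehyde acetal (dioxolanone) is C-acylated with retention to set quaternary C7; the same ring later serves as activated C6 acyl donor and O7 protection and leaves as pivalaldehyde.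
5. The alkynone comes from (S)-2-methylbutan-1-ol by two Wittig homologations and a Weinreb ketone synthesis. Ring order: ring B of both halves, then ring A of both halves, in one pot.

Key step: step 8

Assumption: the C7 centers are taken exactly as written in the SMILES (S in both halves of the target), which maps onto (R)-lactic acid; the two phosphoranes, (E)-3-ethoxyacryloyl chloride and 1-propynylmagnesium bromide are taken as commercial reagents.

**Route**

Step 1
Reactants: 1 (R)-lactic acid
Product: 2 (2R,5R)-2-tert-butyl-5-methyl-1,3-dioxolan-4-one (cis)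
Conditions: t-BuCHO, TsOH·H2O (cat.), H2SO4 (cat.), pentane, reflux, Dean–Stark; crystallisation from pentane/Et2O, −78 °C
Reagents that add atoms: pivalaldehyde CC(C)(C)C=O
Why: Acid-catalysed acetalisation with azeotropic removal of water (the dioxolanone used for self-regeneration of stereocenters) leaves the lactate center untouched and sets the new acetal center C2 under thermodynamic control cis to the C5 methyl, the cis isomer being enriched by low-temperature crystallisation.

Step 2
Reactants: 2 (2R,5R)-2-tert-butyl-5-methyl-1,3-dioxolan-4-one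
Product: 4 (2R,5S)-2-tert-butyl-5-[(2E)-3-ethoxyprop-2-enoyl]-5-methyl-1,3-dioxolan-4-one, via lithium dioxolanone enolate 3 (not isolated)
Conditions: LiN(iPr)2 (commercial solution), THF, −78 °C; then cannulated into (E)-EtOCH=CHCOCl, THF, −78 to −40 °C
Reagents that add atoms: (E)-3-ethoxyacryloyl chloride CCO/C=C/C(Cl)=O
Why: Claisen-type C-acylation of the lithium ester enolate by the acid chloride should take place on the face opposite the tert-butyl group, so the acyl group takes the place of the former lactate hydrogen (net retention, quaternary C5 = future C7), and the product, lacking an α-hydrogen, can be neither deprotonated nor racemised.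

Step 3
Reactants: 4 (2R,5S)-2-tert-butyl-5-[(2E)-3-ethoxyprop-2-enoyl]-5-methyl-1,3-dioxolan-4-one (2 equiv); 5 butane-1,4-diamine (putrescine)
Product: 6 bis-enaminone (2R,2'R,5S,5'S)-5,5'-{butane-1,4-diylbis[azanediyl(2Z)-1-oxoprop-2-ene-3,1-diyl]}bis(2-tert-butyl-5-methyl-1,3-dioxolan-4-one)
Conditions: CH2Cl2, 0 °C to rt
Reagents that add atoms: none
Why: Vinylogous transamidation (conjugate addition–elimination of the primary amine at the β-ethoxy enone) is far faster than aminolysis of the hindered acetal-lactone and should give the hydrogen-bonded Z enaminone at both ends of the diamine without touching a stereocenter.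

Step 4
Reactants: 7 (S)-2-methylbutan-1-ol
Product: 9 ethyl (2E,4S)-2,4-dimethylhex-2-enoate, via (S)-2-methylbutanal 8 (not isolated)
Conditions: TEMPO (cat.), PhI(OAc)2, CH2Cl2, rt; then Ph3P=C(Me)CO2Et, rt
Reagents that add atoms: ethyl 2-(triphenylphosphoranylidene)propanoate CCOC(=O)C(C)=P(c1ccccc1)(c1ccccc1)c1ccccc1
Why: One-pot TEMPO/PhI(OAc)2 oxidation followed by Wittig olefination with the stabilised ylide should give the E trisubstituted enoate, and consuming the α-chiral aldehyde at room temperature as soon as it forms guards the S center against epimerisation.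

Step 5
Reactants: 9 ethyl (2E,4S)-2,4-dimethylhex-2-enoate
Product: 10 (2E,4S)-2,4-dimethylhex-2-en-1-ol
Conditions: iBu2AlH, CH2Cl2, −78 °C; MeOH, then Na2SO4·10H2O
Reagents that add atoms: none
Why: 1,2-Reduction of the conjugated ester by iBu2AlH at low temperature gives the allylic alcohol without affecting the alkene geometry or the allylic stereocenter.

Step 6
Reactants: 10 (2E,4S)-2,4-dimethylhex-2-en-1-ol
Product: 12 (2E,4E,6S)-N-methoxy-N,4,6-trimethylocta-2,4-dienamide, via (2E,4S)-2,4-dimethylhex-2-enal 11 (not isolated)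
Conditions: MnO2 (activated, excess), Ph3P=CHC(O)N(OMe)Me, CH2Cl2, rt to 40 °C
Reagents that add atoms: N-methoxy-N-methyl-2-(triphenylphosphoranylidene)acetamide CON(C)C(=O)C=P(c1ccccc1)(c1ccccc1)c1ccccc1
Why: Tandem allylic oxidation with MnO2 and Wittig olefination traps the volatile enal as it forms, and the amide-stabilised ylide should deliver the new disubstituted alkene with E geometry.

Step 7
Reactants: 12 (2E,4E,6S)-N-methoxy-N,4,6-trimethylocta-2,4-dienamide
Product: 13 (5E,7E,9S)-7,9-dimethylundeca-5,7-dien-2-yn-4-one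
Conditions: CH3C≡CMgBr, THF, −20 to 0 °C; inverse quench into cold 1 M aq. HCl
Reagents that add atoms: 1-propynylmagnesium bromide CC#C[Mg]Br
Why: Weinreb ketone synthesis, in which the alkynyl Grignard reagent adds once to the N-methoxy-N-methylamide carbonyl and not in conjugate fashion, should give the cross-conjugated alkynone, the cold acidic quench keeping the liberated amine from adding to the ynone.

Step 8
Reactants: 6 bis-enaminone; 13 (5E,7E,9S)-7,9-dimethylundeca-5,7-dien-2-yn-4-one (2.2 equiv)
Product: 17 (7R,7'R)-2,2'-(butane-1,4-diyl)bis{3-[(1E,3E,5S)-3,5-dimethylhepta-1,3-dien-1-yl]-7-hydroxy-7-methylisoquinoline-6,8(2H,7H)-dione}, via bis-aminodienone Michael adduct 14 (not isolated), via bis-pyridinium diacetate 15 (not isolated), via bis-anhydrobase 16 (not isolated)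
Conditions: AcOH/PhMe 1:5, 50 °C; evaporation; then DBU (6 equiv), MeCN, 0 °C to rt (one pot)
Reagents that add atoms: none
Why: Proposed new method: acid-promoted Michael addition of the enaminone carbon C8a to the alkynone β-carbon C4a gives aminodienone 14, E-to-Z isomerisation and cyclodehydration of N2 onto the C3 ketone give the 3-acyl-4-methylpyridinium 15 (ring B), and DBU then generates anhydrobase 16, whose exocyclic C5 attacks the dioxolanone carbonyl C6 so that the adduct collapses to the C6 ketone, pivalaldehyde and the free C7 hydroxyl (ring A). The closest known reaction types are the acid-catalysed one-pot Bohlmann–Rahtz pyridine synthesis (enamine plus alkynone), the closure of N-alkyl 5-aminopenta-2,4-dienones to pyridinium salts known from pyrylium-to-pyridinium exchange, and the acylation of 4-picolinium anhydrobases by esters; new are the secondary bis-enaminone as enamine partner and the telescoped lactone Claisen closure. Ring B closes by 6-exo-trig attack of N2 on the C3 carbonyl followed by aromatising loss of water, and ring A by 6-exo-trig Claisen attack of C5 on the lactone carbonyl, which the tether delivers to the face anti to the tert-butyl group. No stereocenter is formed: C7 is quaternary and not enolisable and none of its four bonds is broken (only the O7–acetal bond is cleaved), so the configuration from (R)-lactic acid is carried through, and C5' is remote from the basic site. The step needs C- rather than N-attack of the enaminone, the alkyne rather than the dienone as acceptor, and the 4-methyl group (C5) rather than the remote allylic positions as the site of deprotonation; these are secured by the hydrogen-bonded, delocalised N–H of the Z vinylogous amide (soft carbon nucleophile at C8a), by the much higher electrophilicity of the alkynone β-carbon than of the δ-branched dienone, and by the far higher acidity of the methyl group flanked by the C8 acyl group. The driving force is formation of the aromatic pyridinium and then of the stabilised vinylogous pyridone with irreversible loss of pivalaldehyde.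

Step 9
Reactants: 17 bis(7-hydroxy) vinylogous pyridone dimer
Product: 18 (7S,7'S)-2,2'-(butane-1,4-diyl)bis{5-chloro-3-[(1E,3E,5S)-3,5-dimethylhepta-1,3-dien-1-yl]-7-hydroxy-7-methylisoquinoline-6,8(2H,7H)-dione}
Conditions: NCS (2.05 equiv), MeCN/CH2Cl2, −20 to 0 °C, dark
Reagents that add atoms: N-chlorosuccinimide O=C1CCC(=O)N1Cl
Why: Electrophilic α-chlorination of a push–pull enaminone with N-chlorosuccinimide should occur at C5, the carbon α to C6=O that terminates both enamine paths from N2 (through C1=C8a and through C3=C4) and is therefore the most nucleophilic site of each chromophore, while one equivalent per half at low temperature should spare C4 and the dienes; no stereocenter is involved (the descriptor at C7 changes only because chlorine changes the priorities).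

Step 10
Reactants: 18 bis(5-chloro-7-hydroxy) dimer
Product: 19 penazaphilone I (7,7'-di-O-acetate of 18, 7S,7'S)
Conditions: Ac2O, DMAP, Et3N, CH2Cl2, rt
Reagents that add atoms: acetic anhydride CC(=O)OC(C)=O
Why: DMAP-catalysed O-acetylation of the tertiary α-hydroxy diketone, a standard last step for 7-hydroxy azaphilone-type cores, should proceed with C5 now blocked by chlorine against C-acylation and without breaking any bond to C7, so the configuration is kept.

**Compound list**

1 | (R)-lactic acid | C[C@@H](O)C(=O)O | starting material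
2 | (2R,5R)-2-tert-butyl-5-methyl-1,3-dioxolan-4-one | C[C@H]1O[C@@H](C(C)(C)C)OC1=O | intermediate
3 | lithium (2R)-2-tert-butyl-5-methyl-1,3-dioxol-4-olate (enolate of 2) | CC1=C([O-])O[C@H](C(C)(C)C)O1.[Li+] | intermediate (not isolated)
4 | (2R,5S)-2-tert-butyl-5-[(2E)-3-ethoxyprop-2-enoyl]-5-methyl-1,3-dioxolan-4-one | CCO/C=C/C(=O)[C@]1(C)O[C@@H](C(C)(C)C)OC1=O | intermediate
5 | butane-1,4-diamine (putrescine) | NCCCCN | starting material
6 | (2R,2'R,5S,5'S)-5,5'-{butane-1,4-diylbis[azanediyl(2Z)-1-oxoprop-2-ene-3,1-diyl]}bis(2-tert-butyl-5-methyl-1,3-dioxolan-4-one) | O=C(/C=C\NCCCCN/C=C\C(=O)[C@]1(C)O[C@@H](C(C)(C)C)OC1=O)[C@]1(C)O[C@@H](C(C)(C)C)OC1=O | intermediate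
7 | (S)-2-methylbutan-1-ol | CC[C@H](C)CO | starting material
8 | (S)-2-methylbutanal | CC[C@H](C)C=O | intermediate (not isolated)
9 | ethyl (2E,4S)-2,4-dimethylhex-2-enoate | CC[C@H](C)/C=C(C)/C(=O)OCC | intermediate
10 | (2E,4S)-2,4-dimethylhex-2-en-1-ol | CC[C@H](C)/C=C(C)/CO | intermediate
11 | (2E,4S)-2,4-dimethylhex-2-enal | CC[C@H](C)/C=C(C)/C=O | intermediate (not isolated)
12 | (2E,4E,6S)-N-methoxy-N,4,6-trimethylocta-2,4-dienamide | CC[C@H](C)/C=C(C)/C=C/C(=O)N(C)OC | intermediate
13 | (5E,7E,9S)-7,9-dimethylundeca-5,7-dien-2-yn-4-one | CC[C@H](C)/C=C(C)/C=C/C(=O)C#CC | intermediate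
14 | bis-aminodienone Michael adduct (each half: Z enaminone N2–C1H=C8a bearing the dioxolanonyl ketone, and E C4a(CH3)=C4H–C3(=O)–dienyl) | CC[C@H](C)/C=C(C)/C=C/C(=O)/C=C(C)/C(C(=O)[C@]1(C)O[C@@H](C(C)(C)C)OC1=O)=C/NCCCCN/C=C(C(=O)[C@]1(C)O[C@@H](C(C)(C)C)OC1=O)/C(C)=C/C(=O)/C=C/C(C)=C/[C@@H](C)CC | intermediate (not isolated)
15 | 1,1'-(butane-1,4-diyl)bis{2-[(1E,3E,5S)-3,5-dimethylhepta-1,3-dien-1-yl]-4-methyl-5-{[(2R,4S)-2-tert-butyl-4-methyl-5-oxo-1,3-dioxolan-4-yl]carbonyl}pyridin-1-ium} diacetate | CC[C@H](C)/C=C(C)/C=C/c1cc(C)c(C(=O)[C@]2(C)O[C@@H](C(C)(C)C)OC2=O)c[n+]1CCCC[n+]1cc(C(=O)[C@]2(C)O[C@@H](C(C)(C)C)OC2=O)c(C)cc1/C=C/C(C)=C/[C@@H](C)CC.CC(=O)[O-].CC(=O)[O-] | intermediate (not isolated)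
16 | bis-anhydrobase (4-methylidene-1,4-dihydropyridine form of 15, both halves) | CC[C@H](C)/C=C(C)/C=C/C1=CC(=C)C(C(=O)[C@]2(C)O[C@@H](C(C)(C)C)OC2=O)=CN1CCCCN1C=C(C(=O)[C@]2(C)O[C@@H](C(C)(C)C)OC2=O)C(=C)C=C1/C=C/C(C)=C/[C@@H](C)CC | intermediate (not isolated)
17 | (7R,7'R)-2,2'-(butane-1,4-diyl)bis{3-[(1E,3E,5S)-3,5-dimethylhepta-1,3-dien-1-yl]-7-hydroxy-7-methylisoquinoline-6,8(2H,7H)-dione} | CC[C@H](C)/C=C(C)/C=C/C1=CC2=CC(=O)[C@@](C)(O)C(=O)C2=CN1CCCCN1C=C2C(=O)[C@](C)(O)C(=O)C=C2C=C1/C=C/C(C)=C/[C@@H](C)CC | intermediate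
18 | (7S,7'S)-2,2'-(butane-1,4-diyl)bis{5-chloro-3-[(1E,3E,5S)-3,5-dimethylhepta-1,3-dien-1-yl]-7-hydroxy-7-methylisoquinoline-6,8(2H,7H)-dione} | CC[C@H](C)/C=C(C)/C=C/C1=CC2=C(Cl)C(=O)[C@@](C)(O)C(=O)C2=CN1CCCCN1C=C2C(=O)[C@](C)(O)C(=O)C(Cl)=C2C=C1/C=C/C(C)=C/[C@@H](C)CC | intermediate
19 | penazaphilone I (7S,7'S; 7,7'-diacetate of 18) | CC[C@H](C)/C=C(C)/C=C/C1=CC2=C(Cl)C(=O)[C@@](C)(OC(C)=O)C(=O)C2=CN1CCCCN1C=C2C(=O)[C@](C)(OC(C)=O)C(=O)C(Cl)=C2C=C1/C=C/C(C)=C/[C@@H](C)CC | target

**Step count and risks**

Total step count: 10 steps. Longest linear sequence: 7 steps (steps 4, 5, 6, 7, 8, 9, 10 from (S)-2-methylbutan-1-ol); the lactic acid branch is 3 steps before the key step.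

Steps most likely to fail:

1. Step 8 (proposed new method). The hindered secondary enaminone may add too slowly or through nitrogen. The enaminone N–H may acylate itself on the dioxolanone carbonyl (six-membered lactam) before annulation. The acyl-stabilised anhydrobase may be too weak a nucleophile for the hindered lactone, or prolonged base may erode the C5' center by vinylogous deprotonation. The fallback uses known chemistry, sets out from 4 and 13 and returns at 17. Ammonia (NH3 in MeOH, 0 °C) should convert 4 into the primary enaminone (2R,5S)-5-[(2Z)-3-aminoprop-2-enoyl]-2-tert-butyl-5-methyl-1,3-dioxolan-4-one F1. A standard Bohlmann–Rahtz pyridine synthesis of F1 with 13 (AcOH/PhMe, 50 °C) should give the 3-acyl-4-methylpyridine (2R,5S)-2-tert-butyl-5-({6-[(1E,3E,5S)-3,5-dimethylhepta-1,3-dien-1-yl]-4-methylpyridin-3-yl}carbonyl)-5-methyl-1,3-dioxolan-4-one F2. Lateral deprotonation of the 4-methyl group with LiN(SiMe3)2 (2.2 equiv, THF, −78 °C) and intramolecular Claisen attack on the dioxolanone carbonyl, with loss of pivalaldehyde, should give the bicycle (7R)-3-[(1E,3E,5S)-3,5-dimethylhepta-1,3-dien-1-yl]-6,7-dihydroxy-7-methylisoquinolin-8(7H)-one F3 (drawn as its 6-enol). Two Menshutkin alkylations with 1,4-diiodobutane (0.5 equiv, MeCN, 70 °C) should give the 2,2'-(butane-1,4-diyl)bis-isoquinolinium diiodide F4, and NaHCO3 removes the two O6 protons to give 17, where the route is rejoined.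

2. Step 9. Poor site selectivity (competing attack at C4 or on the dienyl chains) or over-chlorination of the electron-rich dimer. The fallback moves the halogenation to the monomeric pyridine stage, sets out from 4 and 13 and returns at 18. After passage through F1, F2 and F3 as described above, ring B of F3 is an electron-poor pyridine and the C5=C6 enol is its only nucleophilic carbon. NCS (1 equiv, CH2Cl2, 0 °C) should therefore give (7R)-5-chloro-3-[(1E,3E,5S)-3,5-dimethylhepta-1,3-dien-1-yl]-6,7-dihydroxy-7-methylisoquinolin-8(7H)-one F5. Double alkylation with 1,4-diiodobutane (MeCN, 70 °C) should give the 5,5'-dichloro bis-isoquinolinium diiodide F6, and NaHCO3 gives 18 directly.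

3. Step 2. O-acylation of the tetrasubstituted enolate, or thermal decomposition of the enolate before it is acylated, instead of C-acylation. The fallback replaces acylation by an aldol/oxidation sequence, sets out from 2 (through enolate 3) and returns at 6. Aldol addition to 3-(trimethylsilyl)propynal (THF, −78 °C, attack again anti to tert-butyl, carbinol configuration irrelevant) should give (2R,5S)-2-tert-butyl-5-[1-hydroxy-3-(trimethylsilyl)prop-2-yn-1-yl]-5-methyl-1,3-dioxolan-4-one F7. Dess–Martin periodinane should give the silyl ynone (2R,5S)-2-tert-butyl-5-methyl-5-[3-(trimethylsilyl)prop-2-ynoyl]-1,3-dioxolan-4-one F8. Bu4NF buffered with AcOH (THF, −20 °C) should give the terminal ynone (2R,5S)-2-tert-butyl-5-methyl-5-(prop-2-ynoyl)-1,3-dioxolan-4-one F9. Conjugate addition of 5 (0.5 equiv, CH2Cl2, 0 °C) to two molecules of F9 gives 6, where the route is rejoined.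

**Further compounds**

F1 | step 8 | (2R,5S)-5-[(2Z)-3-aminoprop-2-enoyl]-2-tert-butyl-5-methyl-1,3-dioxolan-4-one | N/C=C\C(=O)[C@]1(C)O[C@@H](C(C)(C)C)OC1=O
F2 | step 8 | (2R,5S)-2-tert-butyl-5-({6-[(1E,3E,5S)-3,5-dimethylhepta-1,3-dien-1-yl]-4-methylpyridin-3-yl}carbonyl)-5-methyl-1,3-dioxolan-4-one | CC[C@H](C)/C=C(C)/C=C/c1cc(C)c(C(=O)[C@]2(C)O[C@@H](C(C)(C)C)OC2=O)cn1
F3 | step 8 | (7R)-3-[(1E,3E,5S)-3,5-dimethylhepta-1,3-dien-1-yl]-6,7-dihydroxy-7-methylisoquinolin-8(7H)-one | CC[C@H](C)/C=C(C)/C=C/c1cc2C=C(O)[C@@](C)(O)C(=O)c2cn1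
F4 | step 8 | (7R,7'R)-2,2'-(butane-1,4-diyl)bis{3-[(1E,3E,5S)-3,5-dimethylhepta-1,3-dien-1-yl]-6,7-dihydroxy-7-methyl-8-oxo-7,8-dihydroisoquinolin-2-ium} diiodide | CC[C@H](C)/C=C(C)/C=C/c1cc2C=C(O)[C@@](C)(O)C(=O)c2c[n+]1CCCC[n+]1cc2C(=O)[C@](C)(O)C(O)=Cc2cc1/C=C/C(C)=C/[C@@H](C)CC.[I-].[I-]
F5 | step 9 | (7R)-5-chloro-3-[(1E,3E,5S)-3,5-dimethylhepta-1,3-dien-1-yl]-6,7-dihydroxy-7-methylisoquinolin-8(7H)-one | CC[C@H](C)/C=C(C)/C=C/c1cc2C(Cl)=C(O)[C@@](C)(O)C(=O)c2cn1
F6 | step 9 | (7R,7'R)-2,2'-(butane-1,4-diyl)bis{5-chloro-3-[(1E,3E,5S)-3,5-dimethylhepta-1,3-dien-1-yl]-6,7-dihydroxy-7-methyl-8-oxo-7,8-dihydroisoquinolin-2-ium} diiodide | CC[C@H](C)/C=C(C)/C=C/c1cc2C(Cl)=C(O)[C@@](C)(O)C(=O)c2c[n+]1CCCC[n+]1cc2C(=O)[C@](C)(O)C(O)=C(Cl)c2cc1/C=C/C(C)=C/[C@@H](C)CC.[I-].[I-]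
F7 | step 2 | (2R,5S)-2-tert-butyl-5-[1-hydroxy-3-(trimethylsilyl)prop-2-yn-1-yl]-5-methyl-1,3-dioxolan-4-one (both carbinol epimers) | C[Si](C)(C)C#CC(O)[C@]1(C)O[C@@H](C(C)(C)C)OC1=O
F8 | step 2 | (2R,5S)-2-tert-butyl-5-methyl-5-[3-(trimethylsilyl)prop-2-ynoyl]-1,3-dioxolan-4-one | C[Si](C)(C)C#CC(=O)[C@]1(C)O[C@@H](C(C)(C)C)OC1=O
F9 | step 2 | (2R,5S)-2-tert-butyl-5-methyl-5-(prop-2-ynoyl)-1,3-dioxolan-4-one | C#CC(=O)[C@]1(C)O[C@@H](C(C)(C)C)OC1=O
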